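in all of them: Q 34 mM; J 0.19 mM
- larch: X 6.8 mM; the very flask that is asked about, followed so far
- flask: X 6.80 mM; time 8.0 d

larch run (percent of the Q charged)

| time / d | D / % | Q / % |
|---|---|---|
| 0.333 | 10 | 77 |
| 1.04 | 21 | 55 |
| 1.67 | 33 | 45 |
| 3.00 | 52 | 29 |
| 4.00 | 58 | 24 |

(standard deviation of a reading: 2 percentage points)

- the average divides the monomer in chains by the number of chains begun, living and dead together
- the numbers in the tables scatter with a standard deviation of 2 percentage points
- the earlier runs do not show the number of chains; that part of a forecast is a guess

1. whether the average number of monomer units in a chain (chains begun, living or dead) reaches 40 by 8.0 d (yes / no)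
2. average number of monomer units in a chain (chains begun, living or dead) at 8.0 d

1. The constants of this flask are unknown, but its charges fold into one number. J, the limiting reagent for the count of chains, is charged at a fraction j = 0.559% of Q.

2. D and Q together read 82.0% at 4.00 d, with a scatter of 2 percentage points on each reading, and X is charged at a fraction x = 20.0% of Q. So the readings allow X to take its equivalent of Q away from the chains.

3. The charge length, the share of Q left after X divided by j, is 143. It is the average length of a chain when that share of Q has entered chains, if J begins one chain apiece. The wanted 40 is about a quarter of it, so the answer reads yes.

4. One number is not enough, since it holds no time and its chain count is a guess. Between 1.04 d and 4.00 d Q falls at a read rate of 0.280 /d. Carried to 8.0 d, this leaves 7.83% of Q, so this reckoning commits to a length of 129.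

The forecast answers yes and gives a length of 130, on the supposition that “each J starts one chain”.

    Q + J → E + D (k = 35.0 /M/h)
    Q + E → D + E, rate k2*[E]*[Q] (k = 72.0 /M/h)
    Q + J → L (k = 0.250 /M/h)
    X + Q → G (k = 11.0 /M/h)

The flask gives yes and 134, which is 93.7% of the charge length. At 8.00 d the living end E stands at 0.189 mM against 0.19 mM of J charged. The wanted length is 28.0% of the charge length, so the reacted share of Q at that point should be x plus this part of what X leaves, 42.4%. The flask reaches 40 at 0.985 d, with 42.2% of Q reacted.

Readings and results were computed from invented constants.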